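**Retrosynthetic overview**

- The route rests on the C7–C7' bond, which joins two benzene rings that each carry oxygen on C4, C5, C6 and C7a, so the axis has four ortho oxygens (C6, C6', C7a, C7a'). Ellagic acid already holds this biaryl with the C4/C5/C6 oxygens in place, but has its lactone carbonyl carbons on C7a/C7a', where the target has O1/O1'.
- Last disconnections: the O1–C2 and O1'–C2' hemiketal bonds (both furanone rings close last), the C2 oxygens (SeO2), and the C3a–C3 bonds (Fries shift of a propanoate on the C7a oxygen).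
- Key disconnection: the C7a–O and C7a'–O bonds, made by a twofold Dakin-type oxidation of the biaryl 2,2'-dialdehyde.
- The dialdehyde comes from ellagic acid by O-methylation, lactone reduction, benzylation of the released C6 phenols and oxidation; no biaryl coupling is needed.
- Ring order: both benzene rings and the axis are bought; the axis is resolved after the Fries step; the furanone rings close in step 9 and C2/C2' are fixed in step 10.

Key step: step 5

Atom numbers are those of the benzofuran-3(2H)-one halves of the target (O1, C2, C3, C3a, C4 to C7, C7a; primes for the second half) and are used for the biphenyl intermediates as well.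

Assumption: the SMILES fixes C2 and C2' (both R) but not the sense of the C7–C7' axis, which SMILES cannot show and which is therefore given in the names. With four ortho oxygens the axis is taken to be configurationally stable, and the route is written for the (aR) axis. C2 and C2' are hemiketal carbons that epimerise through the open 1,2-diketone, so they are set last, by crystallisation on the resolved axis. If the (aR) series should settle as 2S,2'S, the (aS) antipode from the same resolution is carried through steps 9 and 10 instead, which by mirror symmetry then gives 2R,2'R.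

**Route**

Step 1
Reactants: 1 ellagic acid; 2 dimethyl sulfate
Product: 3 3,3',4,4'-tetra-O-methylellagic acid (both lactones intact)
Conditions: Me2SO4, K2CO3, dry DMF, 60 °C
Reagents that add atoms: dimethyl sulfate COS(=O)(=O)OC
Why: Williamson O-methylation of the four phenols under anhydrous carbonate conditions leaves the two aryl lactones closed, so the C6/C6' oxygens stay distinguished from the C4 and C5 oxygens.

Step 2
Reactants: 3 3,3',4,4'-tetra-O-methylellagic acid
Product: 4 6,6'-bis(hydroxymethyl)-3,3',4,4'-tetramethoxybiphenyl-2,2'-diol (racemic axis)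
Conditions: LiAlH4, THF, reflux (3 added as a fine suspension); aq. KNaC4H4O6 work-up at pH about 7
Reagents that add atoms: none
Why: LiAlH4 reduction of the two aryl ester (lactone) carbonyls gives the benzylic alcohols on C7a/C7a' and releases the C6/C6' phenols, and the neutral work-up avoids acid-induced closure of the electron-rich benzylic alcohol onto the neighbouring phenol.

Step 3
Reactants: 4 6,6'-bis(hydroxymethyl)-3,3',4,4'-tetramethoxybiphenyl-2,2'-diol; 5 benzyl bromide
Product: 6 [6,6'-bis(benzyloxy)-4,4',5,5'-tetramethoxybiphenyl-2,2'-diyl]dimethanol (racemic axis)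
Conditions: BnBr, K2CO3, DMF, rt to 40 °C
Reagents that add atoms: benzyl bromide BrCc1ccccc1
Why: Williamson etherification in which K2CO3 deprotonates only the phenols, so the C6/C6' oxygens are benzylated and the benzylic alcohols stay free.

Step 4
Reactants: 6 [6,6'-bis(benzyloxy)-4,4',5,5'-tetramethoxybiphenyl-2,2'-diyl]dimethanol
Product: 7 6,6'-bis(benzyloxy)-4,4',5,5'-tetramethoxybiphenyl-2,2'-dicarbaldehyde (racemic axis)
Conditions: (COCl)2, DMSO, CH2Cl2, −78 °C; Et3N, −78 °C to 0 °C
Reagents that add atoms: none
Why: Swern oxidation activates both benzylic alcohols before base is added, so no hydroxy aldehyde is present that could close to a seven-membered lactol and be over-oxidised to a lactone, as can happen with a slow heterogeneous oxidant such as MnO2.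

Step 5
Reactants: 7 6,6'-bis(benzyloxy)-4,4',5,5'-tetramethoxybiphenyl-2,2'-dicarbaldehyde
Product: 9 6,6'-bis(benzyloxy)-4,4',5,5'-tetramethoxybiphenyl-2,2'-diol (racemic axis), via bis(formate) 8 (not isolated)
Conditions: mCPBA (dried), CH2Cl2, 0 °C to rt; aq. Na2S2O3 wash; then K2CO3 (cat.), MeOH, 0 °C, argon
Reagents that add atoms: mCPBA OOC(=O)c1cccc(Cl)c1
Why: Each aldehyde adds the peracid to give a Criegee adduct in which the aryl group migrates from carbon to oxygen with loss of 3-chlorobenzoate, and methanolysis of the resulting aryl formate frees the phenol, so each formyl carbon on C7a/C7a' is replaced by oxygen. The closest known reaction type is the peracid Baeyer–Villiger (Dakin-type) oxidation of alkoxybenzaldehydes such as 3,4,5-trimethoxybenzaldehyde to the phenols. No ring is closed, no stereocentre is formed and the axis is not touched. Aryl migration has to win over hydride migration, which would give the carboxylic acid, and this is secured by the C5 methoxy group para to the migrating carbon, helped by the C4 and C6 oxygens and the ortho aryl group. Both aldehydes must be oxidised before any formate is cleaved, because a free C7a phenol would add to the aldehyde on the other ring and the lactol would be oxidised back to a lactone; anhydrous base-free peracid and a separate methanolysis after full conversion secure this. The C6/C6' benzyl ethers block the same lactol closure from the other ortho oxygen.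

Step 6
Reactants: 9 6,6'-bis(benzyloxy)-4,4',5,5'-tetramethoxybiphenyl-2,2'-diol; 10 propanoyl chloride
Product: 11 6,6'-bis(benzyloxy)-4,4',5,5'-tetramethoxybiphenyl-2,2'-diyl dipropanoate (racemic axis)
Conditions: EtCOCl, Et3N, DMAP (cat.), CH2Cl2, 0 °C to rt
Reagents that add atoms: propanoyl chloride CCC(=O)Cl
Why: DMAP-catalysed O-acylation of the two phenols on C7a/C7a', which also protects the air-sensitive electron-rich phenol.

Step 7
Reactants: 11 6,6'-bis(benzyloxy)-4,4',5,5'-tetramethoxybiphenyl-2,2'-diyl dipropanoate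
Product: 12 1,1'-[6,6'-bis(benzyloxy)-2,2'-dihydroxy-4,4',5,5'-tetramethoxybiphenyl-3,3'-diyl]di(propan-1-one) (racemic axis)
Conditions: BF3·OEt2, ClCH2CH2Cl, 60 °C; then H2O
Reagents that add atoms: none
Why: Lewis acid Fries rearrangement moves each propanoyl group to C3a, the only unsubstituted ring carbon, which is ortho to the ester oxygen and to the C4 methoxy group and para to the C6 benzyloxy group, while the mild boron Lewis acid is chosen to spare the benzyl and methyl ethers.

Step 8
Reactants: 12 1,1'-[6,6'-bis(benzyloxy)-2,2'-dihydroxy-4,4',5,5'-tetramethoxybiphenyl-3,3'-diyl]di(propan-1-one)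
Product: 13 (aR)-1,1'-[6,6'-bis(benzyloxy)-2,2'-dihydroxy-4,4',5,5'-tetramethoxybiphenyl-3,3'-diyl]di(propan-1-one)
Conditions: preparative HPLC on amylose tris(3,5-dimethylphenylcarbamate) stationary phase, heptane/i-PrOH
Reagents that add atoms: none
Why: Chromatographic resolution of atropisomers on a chiral stationary phase, possible because the four ortho oxygens (buttressed by the C5 methoxy and C3a acyl groups) should make the axis configurationally stable; the axis, the only permanent stereo element of the target, is fixed here as (aR).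

Step 9
Reactants: 13 (aR)-1,1'-[6,6'-bis(benzyloxy)-2,2'-dihydroxy-4,4',5,5'-tetramethoxybiphenyl-3,3'-diyl]di(propan-1-one)
Product: 15 (aR)-6,6'-bis(benzyloxy)-2,2'-dihydroxy-4,4',5,5'-tetramethoxy-2,2'-dimethyl-7,7'-bi-1-benzofuran-3,3'(2H,2'H)-dione as a mixture of C2/C2' epimers, via open bis(1,2-diketone) 14 (not isolated)
Conditions: SeO2, 1,4-dioxane/H2O, 90 °C
Reagents that add atoms: selenium dioxide O=[Se]=O
Why: Riley oxidation converts the enolisable CH2 next to each aryl ketone into a carbonyl, and the free C7a hydroxyl then adds to this new C2 carbonyl to close each furanone ring as a hemiketal; C2 and C2' form without control here and stay epimerisable.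

Step 10
Reactants: 15 (aR)-6,6'-bis(benzyloxy)-2,2'-dihydroxy-4,4',5,5'-tetramethoxy-2,2'-dimethyl-7,7'-bi-1-benzofuran-3,3'(2H,2'H)-dione (epimer mixture)
Product: 17 (aR,2R,2'R)-2,2',6,6'-tetrahydroxy-4,4',5,5'-tetramethoxy-2,2'-dimethyl-7,7'-bi-1-benzofuran-3,3'(2H,2'H)-dione (target), via debenzylated epimer mixture 16 (not isolated)
Conditions: H2 (1 atm), Pd on carbon, EtOAc, rt; filter; then AcOH (cat.), EtOAc/heptane, slow crystallisation with the mother liquor recycled
Reagents that add atoms: none
Why: Hydrogenolysis of the two aryl benzyl ethers frees the C6/C6' hydroxyls, after which C2 and C2' epimerise by ring-chain tautomerism through the open diketone, and crystallisation-induced diastereomer transformation on the fixed (aR) axis should deposit the C2-symmetric (2R,2'R) isomer.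

**Compound list**

1 | ellagic acid | O=C1Oc2c(O)c(O)cc3c2c2c1cc(O)c(O)c2OC3=O | starting material
2 | dimethyl sulfate | COS(=O)(=O)OC | starting material
3 | 3,3',4,4'-tetra-O-methylellagic acid | O=C1Oc2c(OC)c(OC)cc3c2c2c1cc(OC)c(OC)c2OC3=O | intermediate
4 | 6,6'-bis(hydroxymethyl)-3,3',4,4'-tetramethoxybiphenyl-2,2'-diol (racemic axis) | COc1cc(CO)c(-c2c(CO)cc(OC)c(OC)c2O)c(O)c1OC | intermediate
5 | benzyl bromide | BrCc1ccccc1 | starting material
6 | [6,6'-bis(benzyloxy)-4,4',5,5'-tetramethoxybiphenyl-2,2'-diyl]dimethanol (racemic axis) | COc1cc(CO)c(-c2c(CO)cc(OC)c(OC)c2OCc2ccccc2)c(OCc2ccccc2)c1OC | intermediate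
7 | 6,6'-bis(benzyloxy)-4,4',5,5'-tetramethoxybiphenyl-2,2'-dicarbaldehyde (racemic axis) | COc1cc(C=O)c(-c2c(C=O)cc(OC)c(OC)c2OCc2ccccc2)c(OCc2ccccc2)c1OC | intermediate
8 | 6,6'-bis(benzyloxy)-4,4',5,5'-tetramethoxybiphenyl-2,2'-diyl diformate (racemic axis, not isolated) | COc1cc(OC=O)c(-c2c(OC=O)cc(OC)c(OC)c2OCc2ccccc2)c(OCc2ccccc2)c1OC | intermediate
9 | 6,6'-bis(benzyloxy)-4,4',5,5'-tetramethoxybiphenyl-2,2'-diol (racemic axis) | COc1cc(O)c(-c2c(O)cc(OC)c(OC)c2OCc2ccccc2)c(OCc2ccccc2)c1OC | intermediate
10 | propanoyl chloride | CCC(=O)Cl | starting material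
11 | 6,6'-bis(benzyloxy)-4,4',5,5'-tetramethoxybiphenyl-2,2'-diyl dipropanoate (racemic axis) | COc1cc(OC(=O)CC)c(-c2c(OC(=O)CC)cc(OC)c(OC)c2OCc2ccccc2)c(OCc2ccccc2)c1OC | intermediate
12 | 1,1'-[6,6'-bis(benzyloxy)-2,2'-dihydroxy-4,4',5,5'-tetramethoxybiphenyl-3,3'-diyl]di(propan-1-one) (racemic axis) | COc1c(OC)c(C(=O)CC)c(O)c(-c2c(O)c(C(=O)CC)c(OC)c(OC)c2OCc2ccccc2)c1OCc1ccccc1 | intermediate
13 | (aR)-1,1'-[6,6'-bis(benzyloxy)-2,2'-dihydroxy-4,4',5,5'-tetramethoxybiphenyl-3,3'-diyl]di(propan-1-one) | COc1c(OC)c(C(=O)CC)c(O)c(-c2c(O)c(C(=O)CC)c(OC)c(OC)c2OCc2ccccc2)c1OCc1ccccc1 | intermediate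
14 | (aR)-1,1'-[6,6'-bis(benzyloxy)-2,2'-dihydroxy-4,4',5,5'-tetramethoxybiphenyl-3,3'-diyl]di(propane-1,2-dione) (not isolated) | COc1c(OC)c(C(=O)C(C)=O)c(O)c(-c2c(O)c(C(=O)C(C)=O)c(OC)c(OC)c2OCc2ccccc2)c1OCc1ccccc1 | intermediate
15 | (aR)-6,6'-bis(benzyloxy)-2,2'-dihydroxy-4,4',5,5'-tetramethoxy-2,2'-dimethyl-7,7'-bi-1-benzofuran-3,3'(2H,2'H)-dione (mixture of C2/C2' epimers) | COc1c(OCc2ccccc2)c(-c2c(OCc3ccccc3)c(OC)c(OC)c3c2OC(C)(O)C3=O)c2c(c1OC)C(=O)C(C)(O)O2 | intermediate
16 | (aR)-2,2',6,6'-tetrahydroxy-4,4',5,5'-tetramethoxy-2,2'-dimethyl-7,7'-bi-1-benzofuran-3,3'(2H,2'H)-dione (mixture of C2/C2' epimers, not isolated) | COc1c(O)c(-c2c(O)c(OC)c(OC)c3c2OC(C)(O)C3=O)c2c(c1OC)C(=O)C(C)(O)O2 | intermediate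
17 | (aR,2R,2'R)-2,2',6,6'-tetrahydroxy-4,4',5,5'-tetramethoxy-2,2'-dimethyl-7,7'-bi-1-benzofuran-3,3'(2H,2'H)-dione | COc1c(O)c(-c2c(O)c(OC)c(OC)c3c2O[C@@](C)(O)C3=O)c2c(c1OC)C(=O)[C@](C)(O)O2 | target

**Step count and risks**

Total step count: 10. Longest linear sequence: 10 steps (ellagic acid to 17).

Steps most likely to fail:

1. Step 7. The Lewis acid may strip or shift the benzyl groups on the C6/C6' oxygens, or demethylate the C4 methoxy group next to the new ketone, before both acyl groups have moved. The fallback replaces the acid-mediated acyl shift by directed ortho-metalation. It sets out from 9, which is protected with MOMCl and i-Pr2NEt in CH2Cl2 to give the bis(methoxymethyl ether) F1. Treatment with n-BuLi and TMEDA in THF at 0 °C lithiates C3a and C3a', each lying between the OMOM and the C4 methoxy group, to give the dilithio compound F2. This is trapped with N-methoxy-N-methylpropanamide to give the MOM-protected bis(propiophenone) F3. HCl in MeOH then removes the MOM groups, and the sequence comes back to the route at 12.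

2. Step 5. Hydride migration in the Criegee adduct would give acids, and early loss of one formate would let the phenol close a lactol onto the second aldehyde, so that only one carbon is exchanged for oxygen. The fallback turns the aldehydes into methyl ketones, so that the competing migrating group is methyl and the product ester is a stable acetate. It sets out from 7, to which MeMgBr in THF is added to give the bis(1-hydroxyethyl) compound F4. Dess–Martin periodinane oxidises this to the bis(acetyl) compound F5. Baeyer–Villiger oxidation with mCPBA and NaHCO3 in CH2Cl2 gives the bis(acetate) F6. K2CO3 in MeOH cleaves the acetates, and the sequence comes back to the route at 9.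

3. Step 10. Hydrogenation of the C3 carbonyl, or of the small amount of open 1,2-diketone, may compete while the hindered benzyl ethers are cleaved, and the epimers may crystallise slowly or without selection. The fallback changes the order so that no diketone or hemiketal meets hydrogen. It sets out from 13, which is hydrogenolysed (H2, Pd on carbon, EtOAc) to the tetrahydroxy bis(propiophenone) F7, whose chelated, oxygen-rich aryl ketones resist reduction. SeO2 in wet dioxane then gives the open tetrahydroxy bis(1,2-diketone) F8, which closes to the epimer mixture 16, where the sequence comes back to the route. If crystals do not form, the epimers are separated by reversed-phase chromatography at neutral pH and the unwanted ones are re-equilibrated with a trace of AcOH and recycled to 17.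

Further compounds
F1 | step 7 | 2,2'-bis(benzyloxy)-3,3',4,4'-tetramethoxy-6,6'-bis(methoxymethoxy)biphenyl (racemic axis) | COCOc1cc(OC)c(OC)c(OCc2ccccc2)c1-c1c(OCOC)cc(OC)c(OC)c1OCc1ccccc1
F2 | step 7 | 3,3'-dilithio derivative of F1 (lithium on C3a and C3a') | COCOc1c([Li])c(OC)c(OC)c(OCc2ccccc2)c1-c1c(OCOC)c([Li])c(OC)c(OC)c1OCc1ccccc1
F3 | step 7 | 1,1'-[6,6'-bis(benzyloxy)-4,4',5,5'-tetramethoxy-2,2'-bis(methoxymethoxy)biphenyl-3,3'-diyl]di(propan-1-one) (racemic axis) | COCOc1c(C(=O)CC)c(OC)c(OC)c(OCc2ccccc2)c1-c1c(OCOC)c(C(=O)CC)c(OC)c(OC)c1OCc1ccccc1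
F4 | step 5 | 1,1'-[6,6'-bis(benzyloxy)-4,4',5,5'-tetramethoxybiphenyl-2,2'-diyl]di(ethan-1-ol) (mixture of diastereomers) | COc1cc(C(C)O)c(-c2c(C(C)O)cc(OC)c(OC)c2OCc2ccccc2)c(OCc2ccccc2)c1OC
F5 | step 5 | 1,1'-[6,6'-bis(benzyloxy)-4,4',5,5'-tetramethoxybiphenyl-2,2'-diyl]di(ethan-1-one) (racemic axis) | COc1cc(C(C)=O)c(-c2c(C(C)=O)cc(OC)c(OC)c2OCc2ccccc2)c(OCc2ccccc2)c1OC
F6 | step 5 | 6,6'-bis(benzyloxy)-4,4',5,5'-tetramethoxybiphenyl-2,2'-diyl diacetate (racemic axis) | COc1cc(OC(C)=O)c(-c2c(OC(C)=O)cc(OC)c(OC)c2OCc2ccccc2)c(OCc2ccccc2)c1OC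
F7 | step 10 | (aR)-1,1'-[2,2',6,6'-tetrahydroxy-4,4',5,5'-tetramethoxybiphenyl-3,3'-diyl]di(propan-1-one) | CCC(=O)c1c(O)c(-c2c(O)c(C(=O)CC)c(OC)c(OC)c2O)c(O)c(OC)c1OC
F8 | step 10 | (aR)-1,1'-[2,2',6,6'-tetrahydroxy-4,4',5,5'-tetramethoxybiphenyl-3,3'-diyl]di(propane-1,2-dione) (open form, not isolated) | CC(=O)C(=O)c1c(O)c(-c2c(O)c(C(=O)C(C)=O)c(OC)c(OC)c2O)c(O)c(OC)c1OC
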